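**Strategy**

The route rests on cutting the C7–C8 bond of the germacranolide. The key step exploits the homoallylic alcohol array C13=C11–C7–C8(OH), in which the exocyclic methylene of the γ-lactone sits next to a ring carbinol. A boron trifluoride-promoted SE2' addition of a 3-(tributylstannylmethyl)butenolide, through its γ-carbon C7, to a tethered C8 aldehyde forms C7–C8, closes the ten-membered carbocycle onto the existing lactone, sets C7 and C8, and moves the double bond out to C11=C13. The precursor is an open chain with the (R)-butenolide stannane at one end, two ring-cis trisubstituted alkenes (C4=C5, C1=C10) in the middle and an α-triethylsilyloxy aldehyde (C9/C8) at the other end.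

Key step: step 16

**Remarks**

- Locants follow germacrane numbering throughout, also for open-chain compounds: ring C1–C10, C14 on C10, C15 on C4, lactone oxygen on C6, C11/C12/C13 on C7.
- Structure check: the target is (6R,7S,8S,9R) with a trans-fused 12,6-lactone, a (2R)-2-methylbutanoate on O9 and an angelate, (2Z)-2-methylbut-2-enoate, on O8. In both ring alkenes the ring bonds are cis (4E and 1(10)E by CIP).
- Protecting-group design: O9 is carried as a triethylsilyl (TES) ether, O15 as tert-butyldiphenylsilyl (TBDPS) and O14 as 4-methoxybenzyl (PMB). TES at the hindered C9 can be cleaved cleanly beside the primary TBDPS ether; a bulkier silyl group there would not guarantee this. The C8 aldehyde is unveiled last, without base, because C9–H is both allylic and α to the formyl group.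
- Assumption: the (R,R)-ProPhenol/Me2Zn catalyst adds the acetylide to the Re face of crotonaldehyde (4S alcohol). If the first run shows the opposite sense, the mirror-image ligand is used and nothing else changes.

**Route**

Step 1
Reactants: 1 2-hydroxy-N-methoxy-N-methylacetamide
Product: 2 N-methoxy-N-methyl-2-(triethylsilyloxy)acetamide
Conditions: Et3SiCl, imidazole, CH2Cl2, 0 °C → rt
Reagents that add atoms: chlorotriethylsilane CC[Si](Cl)(CC)CC
Why: Routine silylation of a primary alcohol (silyl ether formation) gives the Weinreb amide that later supplies C8 and C9.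

Step 2
Reactants: 3 acrolein; 4 ethyl (triphenylphosphoranylidene)acetate
Product: 6 ethyl (2Z)-2-iodopenta-2,4-dienoate, via iodo ylide 5 (not isolated)
Conditions: 4, N-iodosuccinimide, CH2Cl2, −20 °C; then 3, −20 °C → rt
Reagents that add atoms: N-iodosuccinimide O=C1CCC(=O)N1I
Why: Wittig olefination with the α-iodinated stabilised ylide places the vinyl group trans to the ester and hence cis to iodine, the geometry later needed for C2 cis to C9 at C1=C10; the minor E isomer should be removable by chromatography.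

Step 3
Reactants: 6 ethyl (2Z)-2-iodopenta-2,4-dienoate
Product: 7 (2Z)-2-iodopenta-2,4-dien-1-ol
Conditions: i-Bu2AlH (2.2 equiv), CH2Cl2, −78 °C; Rochelle salt work-up
Reagents that add atoms: none
Why: i-Bu2AlH reduces the conjugated ester to the allylic alcohol (1,2-reduction) at low temperature without touching the alkenyl iodide or the alkene geometry.

Step 4
Reactants: 7 (2Z)-2-iodopenta-2,4-dien-1-ol
Product: 8 1-{[(2Z)-2-iodopenta-2,4-dien-1-yl]oxymethyl}-4-methoxybenzene
Conditions: NaH, 4-methoxybenzyl chloride, Bu4NI (cat.), THF/DMF, 0 °C → rt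
Reagents that add atoms: 4-methoxybenzyl chloride COc1ccc(CCl)cc1
Why: Williamson etherification of the primary allylic alkoxide installs the PMB ether that masks O14 until the end; the alkenyl iodide is inert to NaH at this temperature.

Step 5
Reactants: 8 1-{[(2Z)-2-iodopenta-2,4-dien-1-yl]oxymethyl}-4-methoxybenzene; 2 N-methoxy-N-methyl-2-(triethylsilyloxy)acetamide
Product: 10 (3Z)-3-[(4-methoxybenzyloxy)methyl]-1-(triethylsilyloxy)hexa-3,5-dien-2-one, via dienyllithium 9 (not isolated)
Conditions: t-BuLi (2 equiv), Et2O, −78 °C; then 2, −78 → −20 °C; aq. NH4Cl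
Reagents that add atoms: none
Why: Iodine–lithium exchange proceeds with retention of alkene geometry, and the dienyllithium adds once to the Weinreb amide (Weinreb ketone synthesis) because the chelated adduct survives until quench, forming the C9–C10 bond.

Step 6
Reactants: 10 (3Z)-3-[(4-methoxybenzyloxy)methyl]-1-(triethylsilyloxy)hexa-3,5-dien-2-one
Product: 11 (2R,3Z)-3-[(4-methoxybenzyloxy)methyl]-1-(triethylsilyloxy)hexa-3,5-dien-2-ol
Conditions: (R)-2-methyl-CBS-oxazaborolidine (0.2 equiv), catecholborane, toluene, −78 °C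
Reagents that add atoms: none
Why: Corey–Bakshi–Shibata reduction with the (R)-oxazaborolidine differentiates the large α-branched dienyl group from the small silyloxymethyl group and should set C9 as R; catecholborane at −78 °C leaves the diene untouched.

Step 7
Reactants: 11 (2R,3Z)-3-[(4-methoxybenzyloxy)methyl]-1-(triethylsilyloxy)hexa-3,5-dien-2-ol
Product: 12 (2R,3Z)-3-[(4-methoxybenzyloxy)methyl]-1,2-bis(triethylsilyloxy)hexa-3,5-diene
Conditions: Et3SiOTf, 2,6-lutidine, CH2Cl2, −78 °C
Reagents that add atoms: triethylsilyl trifluoromethanesulfonate CC[Si](CC)(CC)OS(=O)(=O)C(F)(F)F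
Why: Silylation with the triflate and a hindered base protects the hindered allylic C9 hydroxyl quickly, giving a bis-TES diol whose primary ether can later be cleaved selectively.

Step 8
Reactants: 13 tert-butyldiphenyl(prop-2-yn-1-yloxy)silane; 14 (E)-but-2-enal
Product: 16 (4S,5E)-1-(tert-butyldiphenylsilyloxy)hept-5-en-2-yn-4-ol, via zinc acetylide 15 (not isolated)
Conditions: (R,R)-ProPhenol (20 mol %), Me2Zn (3 equiv), Ph3PO (40 mol %), toluene, 0 °C
Reagents that add atoms: none
Why: ProPhenol/dimethylzinc-catalysed asymmetric alkynylation of an α,β-unsaturated aldehyde, in which the dinuclear zinc complex delivers the acetylide to the Re face of the aldehyde and so sets C6 (4S here, R once the lactone is formed).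

Step 9
Reactants: 16 (4S,5E)-1-(tert-butyldiphenylsilyloxy)hept-5-en-2-yn-4-ol
Product: 18 (2Z,4S,5E)-1-(tert-butyldiphenylsilyloxy)-2-iodohepta-2,5-dien-4-ol, via vinylalanate 17 (not isolated)
Conditions: NaAlH2(OCH2CH2OMe)2 (Red-Al), THF, 0 °C; EtOAc; then I2, −78 → 0 °C
Reagents that add atoms: iodine II
Why: The C6 alkoxide directs trans-hydroalumination of the propargylic alkyne (hydride to C5, aluminium to C4 in a five-membered alanate), and iodine replaces aluminium with retention, fixing iodine cis to C6 so that the later C3 substituent ends ring-cis.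

Step 10
Reactants: 12 (2R,3Z)-3-[(4-methoxybenzyloxy)methyl]-1,2-bis(triethylsilyloxy)hexa-3,5-diene; 18 (2Z,4S,5E)-1-(tert-butyldiphenylsilyloxy)-2-iodohepta-2,5-dien-4-ol
Product: 20 (2E,4S,5E,9Z,11R)-6-[(tert-butyldiphenylsilyloxy)methyl]-10-[(4-methoxybenzyloxy)methyl]-11,12-bis(triethylsilyloxy)dodeca-2,5,9-trien-4-ol, via alkylborane 19 (not isolated)
Conditions: 12, 9-BBN, THF, 0 °C → rt; then 18, Pd(dppf)Cl2 (10 mol %), AsPh3, Cs2CO3, DMF/H2O, rt
Reagents that add atoms: none
Why: B-alkyl Suzuki–Miyaura coupling, in which 9-BBN adds to the terminal CH2 of the diene (the trisubstituted alkene is too hindered) and zerovalent palladium couples the primary alkylborane with the alkenyl iodide with retention, forming C3–C4 and completing the carbon chain.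

Step 11
Reactants: 20 (2E,4S,5E,9Z,11R)-6-[(tert-butyldiphenylsilyloxy)methyl]-10-[(4-methoxybenzyloxy)methyl]-11,12-bis(triethylsilyloxy)dodeca-2,5,9-trien-4-ol; 21 2-(bromomethyl)acrylic acid
Product: 23 (2E,4S,5E,9Z,11R)-6-[(tert-butyldiphenylsilyloxy)methyl]-10-[(4-methoxybenzyloxy)methyl]-11,12-bis(triethylsilyloxy)dodeca-2,5,9-trien-4-yl 2-(bromomethyl)prop-2-enoate, via acid chloride 22 (not isolated)
Conditions: 21, 1-chloro-N,N,2-trimethylprop-1-en-1-amine, CH2Cl2, 0 °C; then 20, 2,6-lutidine, −20 → 0 °C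
Reagents that add atoms: none
Why: The acid is turned into its chloride under neutral conditions and acylates the C6 alcohol with a non-nucleophilic base (acyl chloride esterification), which avoids nucleophilic amine catalysts that would attack the allylic bromide and leaves the C6 configuration untouched.

Step 12
Reactants: 23 (2E,4S,5E,9Z,11R)-6-[(tert-butyldiphenylsilyloxy)methyl]-10-[(4-methoxybenzyloxy)methyl]-11,12-bis(triethylsilyloxy)dodeca-2,5,9-trien-4-yl 2-(bromomethyl)prop-2-enoate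
Product: 24 (5R)-3-(bromomethyl)-5-{(1E,5Z,7R)-2-[(tert-butyldiphenylsilyloxy)methyl]-6-[(4-methoxybenzyloxy)methyl]-7,8-bis(triethylsilyloxy)octa-1,5-dien-1-yl}furan-2(5H)-one
Conditions: second-generation Grubbs catalyst (10 mol %), toluene (0.005 M), 80 °C, argon sparge
Reagents that add atoms: none
Why: Ring-closing metathesis between the propenyl group and the 1,1-disubstituted acrylate alkene closes the butenolide (five-membered ring, C7=C11) with loss of propene, while the two trisubstituted chain alkenes are too hindered to engage and the neutral medium protects the now acidic C6–H.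

Step 13
Reactants: 24 (5R)-3-(bromomethyl)-5-{(1E,5Z,7R)-2-[(tert-butyldiphenylsilyloxy)methyl]-6-[(4-methoxybenzyloxy)methyl]-7,8-bis(triethylsilyloxy)octa-1,5-dien-1-yl}furan-2(5H)-one
Product: 25 (5R)-3-(bromomethyl)-5-{(1E,5Z,7R)-2-[(tert-butyldiphenylsilyloxy)methyl]-8-hydroxy-6-[(4-methoxybenzyloxy)methyl]-7-(triethylsilyloxy)octa-1,5-dien-1-yl}furan-2(5H)-one
Conditions: PPTS (0.2 equiv), MeOH/CH2Cl2 1:1, 0 °C
Reagents that add atoms: none
Why: Acid-catalysed methanolysis cleaves the primary TES ether much faster than the hindered secondary one at C9 (selective desilylation), and the allylic bromide, butenolide, PMB and TBDPS groups tolerate this mildly acidic protic medium.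

Step 14
Reactants: 25 (5R)-3-(bromomethyl)-5-{(1E,5Z,7R)-2-[(tert-butyldiphenylsilyloxy)methyl]-8-hydroxy-6-[(4-methoxybenzyloxy)methyl]-7-(triethylsilyloxy)octa-1,5-dien-1-yl}furan-2(5H)-one
Product: 26 (5R)-5-{(1E,5Z,7R)-2-[(tert-butyldiphenylsilyloxy)methyl]-8-hydroxy-6-[(4-methoxybenzyloxy)methyl]-7-(triethylsilyloxy)octa-1,5-dien-1-yl}-3-[(tributylstannyl)methyl]furan-2(5H)-one
Conditions: (Bu3Sn)2 (1.5 equiv), Pd2(dba)3 (2.5 mol %), THF, rt, dark
Reagents that add atoms: hexabutylditin CCCC[Sn](CCCC)(CCCC)[Sn](CCCC)(CCCC)CCCC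
Why: Palladium-catalysed allylic stannylation, in which zerovalent palladium ionises the activated allylic bromide and the π-allyl complex takes a stannyl group from the distannane at the unhindered CH2 terminus, giving the conjugated primary allylstannane under neutral conditions that do not epimerise C6.

Step 15
Reactants: 26 (5R)-5-{(1E,5Z,7R)-2-[(tert-butyldiphenylsilyloxy)methyl]-8-hydroxy-6-[(4-methoxybenzyloxy)methyl]-7-(triethylsilyloxy)octa-1,5-dien-1-yl}-3-[(tributylstannyl)methyl]furan-2(5H)-one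
Product: 27 (2R,3Z,7E)-7-[(tert-butyldiphenylsilyloxy)methyl]-3-[(4-methoxybenzyloxy)methyl]-8-{(2R)-5-oxo-4-[(tributylstannyl)methyl]-2,5-dihydrofuran-2-yl}-2-(triethylsilyloxy)octa-3,7-dienal
Conditions: Dess–Martin periodinane, NaHCO3, CH2Cl2, 0 °C; filtered and used crude
Reagents that add atoms: none
Why: Dess–Martin oxidation under bicarbonate buffer gives the aldehyde without base or strong acid, so the allylic α-stereocentre C9 and the allylstannane should survive until the crude aldehyde is cyclised.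

Step 16
Reactants: 27 (2R,3Z,7E)-7-[(tert-butyldiphenylsilyloxy)methyl]-3-[(4-methoxybenzyloxy)methyl]-8-{(2R)-5-oxo-4-[(tributylstannyl)methyl]-2,5-dihydrofuran-2-yl}-2-(triethylsilyloxy)octa-3,7-dienal
Product: 28 (6R,7R,8S,9R)-15-(tert-butyldiphenylsilyloxy)-8-hydroxy-14-(4-methoxybenzyloxy)-9-(triethylsilyloxy)germacra-1(10)Z,4E,11(13)-trien-12,6-olide
Conditions: BF3·OEt2 (3 equiv), CH2Cl2, −78 °C, slow addition of 27 (final 0.002 M); sat. aq. NaHCO3
Reagents that add atoms: none
Why: BF3 binds the C8 aldehyde and the butenolide allylstannane attacks it through its γ-carbon C7 in an open SE2' transition state while the C13–Sn bond, aligned with the π system, is lost as tin fluoride, so C7–C8 forms and the double bond moves out to C11=C13. The closest known reaction type is the Lewis acid-promoted intramolecular addition of an allylstannane to an aldehyde used for medium and large carbocycles, combined with the known γ-selective allylation of aldehydes by 3-(metallomethyl)butenolides. The ten-membered carbocycle closes in the 10-exo-trig mode at the carbonyl, helped by the two ring-cis trisubstituted alkenes that fold the chain and by slow addition at high dilution. C7 is set by attack on the butenolide face opposite the C6 alkenyl substituent (trans-fused lactone), and C8 by the Felkin–Anh preference for attack anti to the C9 silyloxy group (BF3 cannot chelate a silyl ether) together with the syn C7/C8 preference of open transition states of γ-substituted allylstannanes. The step needs the aldehyde to react without prior epimerisation at the allylic C9 and without protodestannylation, which the freshly made crude aldehyde, the low temperature and the ether-masked O14 and O15 should secure.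

Step 17
Reactants: 28 (6R,7R,8S,9R)-15-(tert-butyldiphenylsilyloxy)-8-hydroxy-14-(4-methoxybenzyloxy)-9-(triethylsilyloxy)germacra-1(10)Z,4E,11(13)-trien-12,6-olide; 29 angelic acid
Product: 31 (6R,7S,8S,9R)-8-angeloyloxy-15-(tert-butyldiphenylsilyloxy)-14-(4-methoxybenzyloxy)-9-(triethylsilyloxy)germacra-1(10)Z,4E,11(13)-trien-12,6-olide, via mixed anhydride 30 (not isolated)
Conditions: 29, 2,4,6-trichlorobenzoyl chloride, Et3N, toluene, rt; filter; then 28, toluene, 80 °C
Reagents that add atoms: none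
Why: Esterification through the preformed angelic 2,4,6-trichlorobenzoic anhydride (Yamaguchi-type acylation without DMAP) acylates the only free hydroxyl, O8, under near-neutral conditions that keep the Z geometry of the angelate, do not add to the methylene lactone and give the free O8 little chance to translactonise.

Step 18
Reactants: 31 (6R,7S,8S,9R)-8-angeloyloxy-15-(tert-butyldiphenylsilyloxy)-14-(4-methoxybenzyloxy)-9-(triethylsilyloxy)germacra-1(10)Z,4E,11(13)-trien-12,6-olide
Product: 32 (6R,7S,8S,9R)-8-angeloyloxy-15-(tert-butyldiphenylsilyloxy)-9-hydroxy-14-(4-methoxybenzyloxy)germacra-1(10)Z,4E,11(13)-trien-12,6-olide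
Conditions: HF·pyridine, pyridine, THF, 0 °C
Reagents that add atoms: none
Why: Buffered HF·pyridine removes the secondary TES ether far faster than the primary TBDPS ether (selective fluoride-mediated desilylation), and the mildly acidic medium disfavours acyl migration from O8 to O9.

Step 19
Reactants: 32 (6R,7S,8S,9R)-8-angeloyloxy-15-(tert-butyldiphenylsilyloxy)-9-hydroxy-14-(4-methoxybenzyloxy)germacra-1(10)Z,4E,11(13)-trien-12,6-olide; 33 (R)-2-methylbutanoic acid
Product: 34 (6R,7S,8S,9R)-8-angeloyloxy-15-(tert-butyldiphenylsilyloxy)-14-(4-methoxybenzyloxy)-9-[(2R)-2-methylbutanoyloxy]germacra-1(10)Z,4E,11(13)-trien-12,6-olide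
Conditions: 33, i-PrN=C=N-i-Pr, DMAP (cat.), CH2Cl2, 0 °C → rt
Reagents that add atoms: none
Why: Steglich esterification of the only free hydroxyl, O9, with the enantiopure acid at low temperature, where the α-stereocentre of the acid should not epimerise, places the second ester unambiguously.

Step 20
Reactants: 34 (6R,7S,8S,9R)-8-angeloyloxy-15-(tert-butyldiphenylsilyloxy)-14-(4-methoxybenzyloxy)-9-[(2R)-2-methylbutanoyloxy]germacra-1(10)Z,4E,11(13)-trien-12,6-olide
Product: 35 (6R,7S,8S,9R)-8-angeloyloxy-15-(tert-butyldiphenylsilyloxy)-14-hydroxy-9-[(2R)-2-methylbutanoyloxy]germacra-1(10)Z,4E,11(13)-trien-12,6-olide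
Conditions: DDQ, CH2Cl2/pH 7 buffer 10:1, 0 °C
Reagents that add atoms: none
Why: Oxidative cleavage of the PMB ether with DDQ in buffered wet dichloromethane frees only O14, since the silyl ether, both esters and the methylene lactone are inert to it.

Step 21
Reactants: 35 (6R,7S,8S,9R)-8-angeloyloxy-15-(tert-butyldiphenylsilyloxy)-14-hydroxy-9-[(2R)-2-methylbutanoyloxy]germacra-1(10)Z,4E,11(13)-trien-12,6-olide
Product: 36 (6R,7S,8S,9R)-8-angeloyloxy-15-(tert-butyldiphenylsilyloxy)-9-[(2R)-2-methylbutanoyloxy]-14-oxogermacra-1(10)E,4E,11(13)-trien-12,6-olide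
Conditions: MnO2 (excess), CH2Cl2, rt
Reagents that add atoms: none
Why: MnO2 oxidises the primary allylic alcohol selectively to the enal (allylic oxidation), and the C1=C10 geometry with C2 trans to the formyl group is the thermodynamically preferred one.

Step 22
Reactants: 36 (6R,7S,8S,9R)-8-angeloyloxy-15-(tert-butyldiphenylsilyloxy)-9-[(2R)-2-methylbutanoyloxy]-14-oxogermacra-1(10)E,4E,11(13)-trien-12,6-olide
Product: 37 (6R,7S,8S,9R)-8-angeloyloxy-15-hydroxy-9-[(2R)-2-methylbutanoyloxy]-14-oxogermacra-1(10)E,4E,11(13)-trien-12,6-olide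
Conditions: HF·pyridine, THF, 0 °C → rt
Reagents that add atoms: none
Why: Fluoride-mediated desilylation with HF·pyridine removes the primary TBDPS ether under mildly acidic conditions that the enal, both esters and the methylene lactone tolerate, giving the target.

**Compound list**

1 | 2-hydroxy-N-methoxy-N-methylacetamide | OCC(=O)N(C)OC | starting material
2 | N-methoxy-N-methyl-2-(triethylsilyloxy)acetamide | CC[Si](CC)(CC)OCC(=O)N(C)OC | intermediate
3 | acrolein (prop-2-enal) | C=CC=O | starting material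
4 | ethyl (triphenylphosphoranylidene)acetate | CCOC(=O)C=P(c1ccccc1)(c1ccccc1)c1ccccc1 | starting material
5 | ethyl 2-iodo-2-(triphenylphosphoranylidene)acetate | CCOC(=O)C(I)=P(c1ccccc1)(c1ccccc1)c1ccccc1 | intermediate
6 | ethyl (2Z)-2-iodopenta-2,4-dienoate | C=C/C=C(\I)C(=O)OCC | intermediate
7 | (2Z)-2-iodopenta-2,4-dien-1-ol | C=C/C=C(\I)CO | intermediate
8 | 1-{[(2Z)-2-iodopenta-2,4-dien-1-yl]oxymethyl}-4-methoxybenzene | C=C/C=C(\I)COCc1ccc(OC)cc1 | intermediate
9 | [(2E)-1-(4-methoxybenzyloxy)penta-2,4-dien-2-yl]lithium (lithium cis to the vinyl group) | C=C/C=C(\[Li])COCc1ccc(OC)cc1 | intermediate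
10 | (3Z)-3-[(4-methoxybenzyloxy)methyl]-1-(triethylsilyloxy)hexa-3,5-dien-2-one | C=C/C=C(/COCc1ccc(OC)cc1)C(=O)CO[Si](CC)(CC)CC | intermediate
11 | (2R,3Z)-3-[(4-methoxybenzyloxy)methyl]-1-(triethylsilyloxy)hexa-3,5-dien-2-ol | C=C/C=C(/COCc1ccc(OC)cc1)[C@@H](O)CO[Si](CC)(CC)CC | intermediate
12 | (2R,3Z)-3-[(4-methoxybenzyloxy)methyl]-1,2-bis(triethylsilyloxy)hexa-3,5-diene | C=C/C=C(/COCc1ccc(OC)cc1)[C@@H](O[Si](CC)(CC)CC)CO[Si](CC)(CC)CC | intermediate
13 | tert-butyldiphenyl(prop-2-yn-1-yloxy)silane | C#CCO[Si](c1ccccc1)(c1ccccc1)C(C)(C)C | starting material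
14 | (E)-but-2-enal (crotonaldehyde) | C/C=C/C=O | starting material
15 | methyl{3-[(tert-butyldiphenylsilyl)oxy]prop-1-yn-1-yl}zinc | C[Zn]C#CCO[Si](c1ccccc1)(c1ccccc1)C(C)(C)C | intermediate
16 | (4S,5E)-1-(tert-butyldiphenylsilyloxy)hept-5-en-2-yn-4-ol | C/C=C/[C@H](O)C#CCO[Si](c1ccccc1)(c1ccccc1)C(C)(C)C | intermediate
17 | sodium (5S)-3-[(tert-butyldiphenylsilyloxy)methyl]-2,2-bis(2-methoxyethoxy)-5-[(E)-prop-1-enyl]-2,5-dihydro-1,2-oxaaluminol-2-uide | [Na+].COCCO[Al-]1(OCCOC)O[C@@H](/C=C/C)C=C1CO[Si](c1ccccc1)(c1ccccc1)C(C)(C)C | intermediate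
18 | (2Z,4S,5E)-1-(tert-butyldiphenylsilyloxy)-2-iodohepta-2,5-dien-4-ol | C/C=C/[C@H](O)/C=C(/CO[Si](c1ccccc1)(c1ccccc1)C(C)(C)C)I | intermediate
19 | 9-{(3Z,5R)-4-[(4-methoxybenzyloxy)methyl]-5,6-bis(triethylsilyloxy)hex-3-en-1-yl}-9-borabicyclo[3.3.1]nonane | C(C/C=C(/COCc1ccc(OC)cc1)[C@@H](O[Si](CC)(CC)CC)CO[Si](CC)(CC)CC)B1C2CCCC1CCC2 | intermediate
20 | (2E,4S,5E,9Z,11R)-6-[(tert-butyldiphenylsilyloxy)methyl]-10-[(4-methoxybenzyloxy)methyl]-11,12-bis(triethylsilyloxy)dodeca-2,5,9-trien-4-ol (carbinol carbon = C6) | C/C=C/[C@H](O)/C=C(/CO[Si](c1ccccc1)(c1ccccc1)C(C)(C)C)CC/C=C(/COCc1ccc(OC)cc1)[C@@H](O[Si](CC)(CC)CC)CO[Si](CC)(CC)CC | intermediate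
21 | 2-(bromomethyl)acrylic acid | C=C(CBr)C(=O)O | starting material
22 | 2-(bromomethyl)acryloyl chloride | C=C(CBr)C(Cl)=O | intermediate
23 | (2E,4S,5E,9Z,11R)-6-[(tert-butyldiphenylsilyloxy)methyl]-10-[(4-methoxybenzyloxy)methyl]-11,12-bis(triethylsilyloxy)dodeca-2,5,9-trien-4-yl 2-(bromomethyl)prop-2-enoate | C/C=C/[C@H](OC(=O)C(=C)CBr)/C=C(/CO[Si](c1ccccc1)(c1ccccc1)C(C)(C)C)CC/C=C(/COCc1ccc(OC)cc1)[C@@H](O[Si](CC)(CC)CC)CO[Si](CC)(CC)CC | intermediate
24 | (5R)-3-(bromomethyl)-5-{(1E,5Z,7R)-2-[(tert-butyldiphenylsilyloxy)methyl]-6-[(4-methoxybenzyloxy)methyl]-7,8-bis(triethylsilyloxy)octa-1,5-dien-1-yl}furan-2(5H)-one | BrCC1=C[C@H](OC1=O)/C=C(/CO[Si](c1ccccc1)(c1ccccc1)C(C)(C)C)CC/C=C(/COCc1ccc(OC)cc1)[C@@H](O[Si](CC)(CC)CC)CO[Si](CC)(CC)CC | intermediate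
25 | (5R)-3-(bromomethyl)-5-{(1E,5Z,7R)-2-[(tert-butyldiphenylsilyloxy)methyl]-8-hydroxy-6-[(4-methoxybenzyloxy)methyl]-7-(triethylsilyloxy)octa-1,5-dien-1-yl}furan-2(5H)-one | BrCC1=C[C@H](OC1=O)/C=C(/CO[Si](c1ccccc1)(c1ccccc1)C(C)(C)C)CC/C=C(/COCc1ccc(OC)cc1)[C@@H](O[Si](CC)(CC)CC)CO | intermediate
26 | (5R)-5-{(1E,5Z,7R)-2-[(tert-butyldiphenylsilyloxy)methyl]-8-hydroxy-6-[(4-methoxybenzyloxy)methyl]-7-(triethylsilyloxy)octa-1,5-dien-1-yl}-3-[(tributylstannyl)methyl]furan-2(5H)-one | CCCC[Sn](CCCC)(CCCC)CC1=C[C@H](OC1=O)/C=C(/CO[Si](c1ccccc1)(c1ccccc1)C(C)(C)C)CC/C=C(/COCc1ccc(OC)cc1)[C@@H](O[Si](CC)(CC)CC)CO | intermediate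
27 | (2R,3Z,7E)-7-[(tert-butyldiphenylsilyloxy)methyl]-3-[(4-methoxybenzyloxy)methyl]-8-{(2R)-5-oxo-4-[(tributylstannyl)methyl]-2,5-dihydrofuran-2-yl}-2-(triethylsilyloxy)octa-3,7-dienal (seco-C7/C8 stannylmethyl butenolide aldehyde) | CCCC[Sn](CCCC)(CCCC)CC1=C[C@H](OC1=O)/C=C(/CO[Si](c1ccccc1)(c1ccccc1)C(C)(C)C)CC/C=C(/COCc1ccc(OC)cc1)[C@@H](O[Si](CC)(CC)CC)C=O | intermediate
28 | (6R,7R,8S,9R)-15-(tert-butyldiphenylsilyloxy)-8-hydroxy-14-(4-methoxybenzyloxy)-9-(triethylsilyloxy)germacra-1(10)Z,4E,11(13)-trien-12,6-olide (trans-fused lactone, ring alkenes cis within the ring) | C=C1C(=O)O[C@@H]2/C=C(/CO[Si](c3ccccc3)(c3ccccc3)C(C)(C)C)CC/C=C(/COCc3ccc(OC)cc3)[C@@H](O[Si](CC)(CC)CC)[C@@H](O)[C@@H]12 | intermediate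
29 | angelic acid, (2Z)-2-methylbut-2-enoic acid | C/C=C(/C)C(=O)O | starting material
30 | (2Z)-2-methylbut-2-enoic 2,4,6-trichlorobenzoic anhydride | C/C=C(/C)C(=O)OC(=O)c1c(Cl)cc(Cl)cc1Cl | intermediate
31 | (6R,7S,8S,9R)-8-angeloyloxy-15-(tert-butyldiphenylsilyloxy)-14-(4-methoxybenzyloxy)-9-(triethylsilyloxy)germacra-1(10)Z,4E,11(13)-trien-12,6-olide | C=C1C(=O)O[C@@H]2/C=C(/CO[Si](c3ccccc3)(c3ccccc3)C(C)(C)C)CC/C=C(/COCc3ccc(OC)cc3)[C@@H](O[Si](CC)(CC)CC)[C@@H](OC(=O)/C(C)=C\C)[C@@H]12 | intermediate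
32 | (6R,7S,8S,9R)-8-angeloyloxy-15-(tert-butyldiphenylsilyloxy)-9-hydroxy-14-(4-methoxybenzyloxy)germacra-1(10)Z,4E,11(13)-trien-12,6-olide | C=C1C(=O)O[C@@H]2/C=C(/CO[Si](c3ccccc3)(c3ccccc3)C(C)(C)C)CC/C=C(/COCc3ccc(OC)cc3)[C@@H](O)[C@@H](OC(=O)/C(C)=C\C)[C@@H]12 | intermediate
33 | (R)-2-methylbutanoic acid | CC[C@@H](C)C(=O)O | starting material
34 | (6R,7S,8S,9R)-8-angeloyloxy-15-(tert-butyldiphenylsilyloxy)-14-(4-methoxybenzyloxy)-9-[(2R)-2-methylbutanoyloxy]germacra-1(10)Z,4E,11(13)-trien-12,6-olide | C=C1C(=O)O[C@@H]2/C=C(/CO[Si](c3ccccc3)(c3ccccc3)C(C)(C)C)CC/C=C(/COCc3ccc(OC)cc3)[C@@H](OC(=O)[C@H](C)CC)[C@@H](OC(=O)/C(C)=C\C)[C@@H]12 | intermediate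
35 | (6R,7S,8S,9R)-8-angeloyloxy-15-(tert-butyldiphenylsilyloxy)-14-hydroxy-9-[(2R)-2-methylbutanoyloxy]germacra-1(10)Z,4E,11(13)-trien-12,6-olide | C=C1C(=O)O[C@@H]2/C=C(/CO[Si](c3ccccc3)(c3ccccc3)C(C)(C)C)CC/C=C(/CO)[C@@H](OC(=O)[C@H](C)CC)[C@@H](OC(=O)/C(C)=C\C)[C@@H]12 | intermediate
36 | (6R,7S,8S,9R)-8-angeloyloxy-15-(tert-butyldiphenylsilyloxy)-9-[(2R)-2-methylbutanoyloxy]-14-oxogermacra-1(10)E,4E,11(13)-trien-12,6-olide | C=C1C(=O)O[C@@H]2/C=C(/CO[Si](c3ccccc3)(c3ccccc3)C(C)(C)C)CC/C=C(/C=O)[C@@H](OC(=O)[C@H](C)CC)[C@@H](OC(=O)/C(C)=C\C)[C@@H]12 | intermediate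
37 | (6R,7S,8S,9R)-8-angeloyloxy-15-hydroxy-9-[(2R)-2-methylbutanoyloxy]-14-oxogermacra-1(10)E,4E,11(13)-trien-12,6-olide (CNP0290361.1) | C=C1C(=O)O[C@@H]2/C=C(/CO)CC/C=C(/C=O)[C@@H](OC(=O)[C@H](C)CC)[C@@H](OC(=O)/C(C)=C\C)[C@@H]12 | target

**Totals and risks**

Total step count: 22. Longest linear sequence: 19 steps (steps 2–7, then 10–22); steps 1, 8 and 9 are side branches.

The three steps most likely to fail:

1. Step 16 (key step). The open transition state may not meet all three facial demands at once, so the ring could close with the wrong sense at C8, or closure could be slow enough for protodestannylation and intermolecular allylation to take over. The fallback forms the same bond through a cyclic transition state and then inverts C8. It sets out from bromo alcohol 25: Dess–Martin oxidation should give the bromo aldehyde F1. CrCl2 in THF at high dilution (intramolecular Nozaki–Hiyama–Kishi allylation) then closes C7–C8 through a chair-like allylchromium transition state, which for this γ-substituted allyl unit is expected to favour the C8-epimeric alcohol F2. Mitsunobu esterification of F2 with angelic acid 29 (PPh3, DIAD) inverts C8 and comes back to the route at angelate 31.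

2. Step 14. The π-allylpalladium intermediate may expel the lactone carboxylate (ring opening to a dienoic acid), deliver tin to C7 instead of C13, or couple with allylstannane already formed. The fallback brings tin in before the lactone ring exists and uses no palladium. It sets out from bromoacrylate 23: zinc dust and Bu3SnCl in THF/aq. NH4Cl (Barbier-type stannylation) should give the stannylmethyl acrylate F3; both allyl termini of the open acrylate are equivalent, so the regiochemistry cannot go astray. Ring-closing metathesis as in step 12 gives the stannyl butenolide F4, and PPTS in methanol as in step 13 removes the primary TES ether and comes back to the route at 26.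

3. Step 12. Ring closure onto the hindered, electron-poor alkene that carries the allylic bromide may be slow, with catalyst decay and olefin migration. The fallback closes the ring first and adds the side-chain carbon afterwards; it also bypasses step 11. It sets out from alcohol 20: acryloyl chloride and i-Pr2NEt give the acrylate F5, and ring-closing metathesis onto the unsubstituted acrylate gives the butenolide F6. Morita–Baylis–Hillman hydroxymethylation (aqueous formaldehyde, catalytic PBu3) gives the hydroxymethyl butenolide F7; the integrity of C6 has to be checked at this point. Appel bromination (CBr4, PPh3) comes back to the route at bromide 24.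

**Further compounds**

F1 | step 16 | (2R,3Z,7E)-8-[(2R)-4-(bromomethyl)-5-oxo-2,5-dihydrofuran-2-yl]-7-[(tert-butyldiphenylsilyloxy)methyl]-3-[(4-methoxybenzyloxy)methyl]-2-(triethylsilyloxy)octa-3,7-dienal | BrCC1=C[C@H](OC1=O)/C=C(/CO[Si](c1ccccc1)(c1ccccc1)C(C)(C)C)CC/C=C(/COCc1ccc(OC)cc1)[C@@H](O[Si](CC)(CC)CC)C=O
F2 | step 16 | (6R,7R,8R,9R)-15-(tert-butyldiphenylsilyloxy)-8-hydroxy-14-(4-methoxybenzyloxy)-9-(triethylsilyloxy)germacra-1(10)Z,4E,11(13)-trien-12,6-olide (C8 epimer of 28) | C=C1C(=O)O[C@@H]2/C=C(/CO[Si](c3ccccc3)(c3ccccc3)C(C)(C)C)CC/C=C(/COCc3ccc(OC)cc3)[C@@H](O[Si](CC)(CC)CC)[C@H](O)[C@@H]12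
F3 | step 14 | (2E,4S,5E,9Z,11R)-6-[(tert-butyldiphenylsilyloxy)methyl]-10-[(4-methoxybenzyloxy)methyl]-11,12-bis(triethylsilyloxy)dodeca-2,5,9-trien-4-yl 2-[(tributylstannyl)methyl]prop-2-enoate | C/C=C/[C@H](OC(=O)C(=C)C[Sn](CCCC)(CCCC)CCCC)/C=C(/CO[Si](c1ccccc1)(c1ccccc1)C(C)(C)C)CC/C=C(/COCc1ccc(OC)cc1)[C@@H](O[Si](CC)(CC)CC)CO[Si](CC)(CC)CC
F4 | step 14 | (5R)-5-{(1E,5Z,7R)-2-[(tert-butyldiphenylsilyloxy)methyl]-6-[(4-methoxybenzyloxy)methyl]-7,8-bis(triethylsilyloxy)octa-1,5-dien-1-yl}-3-[(tributylstannyl)methyl]furan-2(5H)-one | CCCC[Sn](CCCC)(CCCC)CC1=C[C@H](OC1=O)/C=C(/CO[Si](c1ccccc1)(c1ccccc1)C(C)(C)C)CC/C=C(/COCc1ccc(OC)cc1)[C@@H](O[Si](CC)(CC)CC)CO[Si](CC)(CC)CC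
F5 | step 12 | (2E,4S,5E,9Z,11R)-6-[(tert-butyldiphenylsilyloxy)methyl]-10-[(4-methoxybenzyloxy)methyl]-11,12-bis(triethylsilyloxy)dodeca-2,5,9-trien-4-yl prop-2-enoate | C/C=C/[C@H](OC(=O)C=C)/C=C(/CO[Si](c1ccccc1)(c1ccccc1)C(C)(C)C)CC/C=C(/COCc1ccc(OC)cc1)[C@@H](O[Si](CC)(CC)CC)CO[Si](CC)(CC)CC
F6 | step 12 | (5S)-5-{(1E,5Z,7R)-2-[(tert-butyldiphenylsilyloxy)methyl]-6-[(4-methoxybenzyloxy)methyl]-7,8-bis(triethylsilyloxy)octa-1,5-dien-1-yl}furan-2(5H)-one | O=C1C=C[C@H](O1)/C=C(/CO[Si](c1ccccc1)(c1ccccc1)C(C)(C)C)CC/C=C(/COCc1ccc(OC)cc1)[C@@H](O[Si](CC)(CC)CC)CO[Si](CC)(CC)CC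
F7 | step 12 | (5R)-5-{(1E,5Z,7R)-2-[(tert-butyldiphenylsilyloxy)methyl]-6-[(4-methoxybenzyloxy)methyl]-7,8-bis(triethylsilyloxy)octa-1,5-dien-1-yl}-3-(hydroxymethyl)furan-2(5H)-one | OCC1=C[C@H](OC1=O)/C=C(/CO[Si](c1ccccc1)(c1ccccc1)C(C)(C)C)CC/C=C(/COCc1ccc(OC)cc1)[C@@H](O[Si](CC)(CC)CC)CO[Si](CC)(CC)CC
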